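- Per J, the charge holds 1.10 equiv of Z and 5.00 equiv of E, more E than Z, so I treat Z as the limiting reagent and ask how it divides between J and E.

| setting | delta | eta | gamma | larch | oak | alder | birch |
|---|---|---|---|---|---|---|---|
| J | 41 mM | 41 mM | 41 mM | 41 mM | 41 mM | 41 mM | 41 mM |
| Z | 1.1 equiv | 1.1 equiv | 1.1 equiv | 1.10 equiv | 1.10 equiv | 1.10 equiv | 1.10 equiv |
| E | 5 equiv | 5 equiv | 5 equiv | 5.00 equiv (fed, over 15.0 min) | 5.00 equiv | 5.00 equiv | 5.00 equiv |
| L | 14 mol% | 9.4 mol% | 21 mol% | 14 mol% | 14 mol% | 14 mol% | 14 mol% |
| remark | run made earlier | run made earlier | run made earlier | all but E at the start; E goes in evenly over 15.0 min, the run ends at 15 min | a single well-mixed tank run continuously and read at steady state, 15 min in it on average | everything together in a closed stirred flask, run for 15 min | a tube with plug flow, the mixed feed as stated, residence time 15 min |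
| time |  |  |  | 15 min |  | 15 min | 15 min |

- delta (time / min: Q / %): 4.00: 66.8; 8.00: 68.9; 12.0: 68.7; 15.0: 68.6
- eta (time / min: Q / %): 3.00: 59.2; 6.00: 66.9; 10.0: 68.7; 12.0: 68.6
- gamma (time / min: Q / %): 1.00: 54.7; 2.00: 64.8; 5.00: 69.6; 12.0: 68.9

(scatter of a reading: 0.3 percentage points)

- the stated concentrations are those of everything mixed, before any reaction; amounts are the same in each set-up
- the feed brings no volume worth counting
- the earlier runs were made in a closed, stirred flask

- the set-up with the highest amount of Q at the outlet or at the end, in percent of the J put in ("none" if the first two lie within 2 percentage points) (larch / oak / alder / birch / none)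
- amount of Q at the outlet or at the end, in percent of the J put in, larch
- amount of Q at the outlet or at the end, in percent of the J put in, oak
- amount of Q at the outlet or at the end, in percent of the J put in, alder
- amount of Q at the outlet or at the end, in percent of the J put in, birch

- Delta at 14 mol% and 4.00 min reads 66.8%, and eta at 9.4 mol% and 6.00 min reads 66.9%, with equal products of loading and time, so I take the rate as first order in L.
- The last readings at the three loadings are 68.6%, 68.6% and 68.9%, a spread of about the scatter 0.3 percentage points. Their mean is a plateau of 68.7%, so L changes the pace of the run but not the split.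
- If the plateau accounts for the Z charged, J took 68.7% and E took the remaining 0.413 equiv, which leaves 91.7% of the E charge and 31.3% of the J charge.
- The rule I carry is the selectivity factor S, the ratio of the two rate constants for taking Z, which equals ln(fraction of J left) over ln(fraction of E left): S = 13.5. Z goes to J and E in the ratio S·J/E, with J and E in equivalents.
- First instants in alder: the ratio is 2.69 parts of Z to J for each part to E.
- Middle: with J at half its charge and E taken at its charge, the ratio is 1.35.
- End: at the plateau it is 0.922, and the readings stop rising. Delta already reads 68.9% at 8.00 min, so I put alder and birch, whose plug flow runs like the flask, on the plateau.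
- Larch: E enters over 15.0 min. Taking J and E each at half charge gives the ratio 2.69, above 1.35. I commit to larch above the plateau, but the size needs the rate.
- Oak: the tank works at outlet J throughout. The balance (1−J)/J = S(1−E)/E with Z at zero gives J 40.0%, so Q is 60.0%, below the plateau. Z remaining at the outlet lowers this mark.
- The forecast names larch as best: 90% (84% to 94%) for larch, 56.7% (52% to 62%) for oak, and 68.7% for alder and 68.7% for birch. Its ground for larch is “Larch keeps E low early, so Z goes mainly to J.” For oak it takes Z at 0.09 where I took zero, and its figure lies below my 60.0%.
- The simulation gives larch as best: 89.9% for larch, 56.2% for oak, 68.5% for alder and 68.5% for birch.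

    J + Z + L → L + Q (k = 66.0 /M²/s)
    E + Z + L → L + X (k = 4.60 /M²/s)
    Q → D (k = 2.30 × 10⁻⁵ /s)

- Each value lies inside the forecast's range. Alder has 92% of its E left, and that fraction raised to S gives J 32.4%, where the flask holds 30%. The answer for birch has moved by 5 points at 1.21 equiv of Z. The neighbour flask, alder with 2.80 equiv of Z, gives 97.8% of Q and keeps 65% of its E. That fraction raised to S gives J 0.295%, and the neighbour flask holds 0.20%.

The numbers in the tables were generated by integration with constants of no real substance; scatter was added.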